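**Strategy**

The oxirane C1–C10 bond is cis-fused to the ten-membered ring (C9 and C2 on one side), so it is the epoxide of a Z-C1=C10 olefin. That olefin is made by ring-closing metathesis, which closes the carbocycle at this bond with the geometry a medium ring enforces. The precursor is a seco-diene (C1 vinyl, C10 isopropenyl) already bent by two cis elements: the 4,5-oxirane, taken from nerol (C1–C6, C15), and the butenolide, built by Nozaki–Hiyama–Kishi union with an enol triflate derived from a catalytic glyoxylate–ene adduct (C8). The C8 hydroxyl then directs epoxidation of C1=C10.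

Key step: step 11

Remark: germacrane numbering is used throughout (ring C1–C10, C14 on C10, C15 on C4, lactone C12 with C11 and C13); compound 12 is taken as a catalogue reagent (otherwise one silylation of methyl 3-hydroxypropanoate).

**Route**

Step 1
Reactants: 1 nerol, (2Z)-3,7-dimethylocta-2,6-dien-1-ol
Product: 2 [(2R,3S)-3-methyl-3-(4-methylpent-3-en-1-yl)oxiran-2-yl]methanol
Conditions: Ti(OiPr)4 (10 mol %), D-(−)-diisopropyl tartrate (12 mol %), t-BuOOH, 4 Å MS, CH2Cl2, −20 °C
Reagents that add atoms: tert-butyl hydroperoxide, CC(C)(C)OO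
Why: Sharpless asymmetric epoxidation, in which the titanium–D-tartrate complex delivers oxygen to one face of the allylic alcohol olefin only, sets C4 (S) and C5 (R), and the Z geometry of nerol fixes C3 and C6 cis on the oxirane.

Step 2
Reactants: 2 [(2R,3S)-3-methyl-3-(4-methylpent-3-en-1-yl)oxiran-2-yl]methanol
Product: 4 3-[(2S,3R)-3-(hydroxymethyl)-2-methyloxiran-2-yl]propanal, via ozonide 3 (not isolated)
Conditions: O3, CH2Cl2, −78 °C; then PPh3, −78 °C to rt
Reagents that add atoms: ozone, [O-][O+]=O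
Why: Ozonolysis with reductive work-up cleaves the only olefin to the C1 aldehyde, the oxirane and the alcohol being inert to ozone at −78 °C.

Step 3
Reactants: 4 3-[(2S,3R)-3-(hydroxymethyl)-2-methyloxiran-2-yl]propanal
Product: 5 [(2R,3S)-3-(but-3-en-1-yl)-3-methyloxiran-2-yl]methanol
Conditions: Ph3PCH3Br, KOtBu, THF, 0 °C; then 4, −78 to 0 °C
Reagents that add atoms: methyltriphenylphosphonium bromide, [Br-].C[P+](c1ccccc1)(c1ccccc1)c1ccccc1
Why: Wittig methylenation (excess ylide covers the free hydroxyl) gives the monosubstituted C1 vinyl group that serves as the fast-initiating metathesis terminus, without touching a stereocentre.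

Step 4
Reactants: 5 [(2R,3S)-3-(but-3-en-1-yl)-3-methyloxiran-2-yl]methanol
Product: 6 (2S,3S)-3-(but-3-en-1-yl)-3-methyloxirane-2-carbaldehyde
Conditions: Dess–Martin periodinane, pyridine, CH2Cl2, 0 °C to rt
Reagents that add atoms: none
Why: Dess–Martin oxidation under buffered conditions should give the α,β-epoxy aldehyde without epimerisation at C5; it is used without storage.

Step 5
Reactants: 7 2-methylpropene; 8 methyl glyoxylate
Product: 9 methyl (2R)-2-hydroxy-4-methylpent-4-enoate
Conditions: (R)-BINOL / TiCl2(OiPr)2 (10 mol %), 4 Å MS, CH2Cl2, −30 °C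
Reagents that add atoms: none
Why: Catalytic asymmetric glyoxylate–ene reaction, in which the BINOL–titanium Lewis acid shields one aldehyde face, sets C8 (R) and delivers C7–C10, C14 and the future metathesis methylene in one step.

Step 6
Reactants: 9 methyl (2R)-2-hydroxy-4-methylpent-4-enoate
Product: 10 methyl (2R)-2-(tert-butyldimethylsilyloxy)-4-methylpent-4-enoate
Conditions: TBSCl, imidazole, DMF, rt
Reagents that add atoms: tert-butyldimethylsilyl chloride, CC(C)(C)[Si](C)(C)Cl
Why: Standard silylation masks the C8 hydroxyl for the enolate, chromium and ruthenium steps.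

Step 7
Reactants: 10 methyl (2R)-2-(tert-butyldimethylsilyloxy)-4-methylpent-4-enoate
Product: 11 (2R)-2-(tert-butyldimethylsilyloxy)-N-methoxy-N,4-dimethylpent-4-enamide
Conditions: MeNH(OMe)·HCl, iPrMgCl, THF, −20 to 0 °C
Reagents that add atoms: N,O-dimethylhydroxylamine hydrochloride, Cl.CNOC
Why: Weinreb amide formation by aminolysis of the ester with the magnesium amide proceeds at low temperature without epimerising the α-silyloxy centre.

Step 8
Reactants: 11 (2R)-2-(tert-butyldimethylsilyloxy)-N-methoxy-N,4-dimethylpent-4-enamide; 12 methyl 3-(tert-butyldimethylsilyloxy)propanoate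
Product: 15 methyl (4R)-4-(tert-butyldimethylsilyloxy)-2-[(tert-butyldimethylsilyloxy)methyl]-6-methyl-3-oxohept-6-enoate (C2 epimers), via lithium enolate 13 (not isolated), via chelated tetrahedral adduct 14 (not isolated)
Conditions: LiN(iPr)2, THF, −78 °C; then 11, −78 to −40 °C; aq NH4Cl
Reagents that add atoms: none
Why: Crossed Claisen-type acylation of the ester enolate by the Weinreb amide joins C7 to C11, the chelated adduct preventing over-addition and the low temperature preventing β-elimination of the silyloxy group; C11 forms as an inconsequential epimer mixture.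

Step 9
Reactants: 15 methyl (4R)-4-(tert-butyldimethylsilyloxy)-2-[(tert-butyldimethylsilyloxy)methyl]-6-methyl-3-oxohept-6-enoate
Product: 17 methyl (2Z,4R)-4-(tert-butyldimethylsilyloxy)-2-[(tert-butyldimethylsilyloxy)methyl]-6-methyl-3-(trifluoromethylsulfonyloxy)hepta-2,6-dienoate, via sodium enolate 16 (not isolated)
Conditions: NaH, Et2O, 0 °C; then Tf2O, −78 to 0 °C
Reagents that add atoms: trifluoromethanesulfonic anhydride, O=S(=O)(OS(=O)(=O)C(F)(F)F)C(F)(F)F
Why: O-sulfonylation of the sodium-chelated enolate, in which the enolate oxygen and the ester carbonyl are held cis, should give the Z enol triflate (C7–O cis to C12) needed for later lactonisation.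

Step 10
Reactants: 17 methyl (2Z,4R)-4-(tert-butyldimethylsilyloxy)-2-[(tert-butyldimethylsilyloxy)methyl]-6-methyl-3-(trifluoromethylsulfonyloxy)hepta-2,6-dienoate; 6 (2S,3S)-3-(but-3-en-1-yl)-3-methyloxirane-2-carbaldehyde
Product: 20 (5R)-5-[(2R,3S)-3-(but-3-en-1-yl)-3-methyloxiran-2-yl]-4-[(1R)-1-(tert-butyldimethylsilyloxy)-3-methylbut-3-en-1-yl]-3-[(tert-butyldimethylsilyloxy)methyl]furan-2(5H)-one, via alkenylchromium dichloride 18 (not isolated), via open-chain hydroxy ester 19 (not isolated)
Conditions: CrCl2 (6 equiv), NiCl2 (5 mol %), DMF, rt; aqueous work-up, then PPTS (cat.), CH2Cl2 if lactonisation is incomplete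
Reagents that add atoms: none
Why: Nozaki–Hiyama–Kishi coupling (zerovalent nickel inserts into the triflate, transmetalation to trivalent chromium) adds the alkenyl group to the aldehyde from the Felkin–Anh face, anti to the oxirane C5–O bond, setting C6 (R); the alkoxide is cis to the ester and closes the butenolide.

Step 11
Reactants: 20 (5R)-5-[(2R,3S)-3-(but-3-en-1-yl)-3-methyloxiran-2-yl]-4-[(1R)-1-(tert-butyldimethylsilyloxy)-3-methylbut-3-en-1-yl]-3-[(tert-butyldimethylsilyloxy)methyl]furan-2(5H)-one
Product: 21 (1(10)Z,4S,5R,6R,8R)-8,13-bis(tert-butyldimethylsilyloxy)-4,5-epoxygermacra-1(10),7(11)-dien-12,6-olide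
Conditions: second-generation Grubbs catalyst RuCl2(=CHPh)(PCy3)(H2IMes) (15 mol %, in portions), 2,3,5,6-tetrafluoro-1,4-benzoquinone (30 mol %), toluene (0.5 mM), 90 °C, argon sparge
Reagents that add atoms: none
Why: The ruthenium alkylidene forms at the monosubstituted C1 vinyl group, adds [2+2] to the 1,1-disubstituted C10 isopropenyl group and cycloreverts with loss of ethylene, forming the C1–C10 bond (ring-closing olefin metathesis; closest known type is closure of lactone-fused ten-membered carbocycles to trisubstituted ring olefins). The ten-membered carbocycle is closed end-to-end by this single bond, the chain being pre-bent by the cis-4,5-oxirane and the C6–C7 edge of the butenolide. No stereocentre is formed; the Z geometry should follow from ring strain, since the E isomer of a ring already holding two cis elements is much less accessible, and it places C9 and C2 on the same side as the cis-fused oxirane requires. The step needs ring closure over dimerisation, which high dilution and portionwise catalyst addition favour. It also needs reaction at C1 and C10 only: the butenolide C7=C11 is tetrasubstituted and electron-poor, and the 4,5-olefin is already masked as the oxirane, so no six-membered ring can form. The quinone suppresses olefin migration by ruthenium hydrides.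

Step 12
Reactants: 21 (1(10)Z,4S,5R,6R,8R)-8,13-bis(tert-butyldimethylsilyloxy)-4,5-epoxygermacra-1(10),7(11)-dien-12,6-olide
Product: 22 (1(10)Z,4S,5R,6R,8R)-4,5-epoxy-8,13-dihydroxygermacra-1(10),7(11)-dien-12,6-olide
Conditions: HF·pyridine, pyridine, THF, 0 °C to rt
Reagents that add atoms: none
Why: Pyridine-buffered fluoride cleavage of both silyl ethers should leave the oxirane, the lactone and the base-sensitive butenolide γ-position untouched.

Step 13
Reactants: 22 (1(10)Z,4S,5R,6R,8R)-4,5-epoxy-8,13-dihydroxygermacra-1(10),7(11)-dien-12,6-olide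
Product: 23 (1(10)Z,4S,5R,6R,8R)-13-acetoxy-4,5-epoxy-8-hydroxygermacra-1(10),7(11)-dien-12,6-olide
Conditions: Ac2O (1.2 equiv), 2,4,6-collidine, CH2Cl2, −20 to 0 °C
Reagents that add atoms: acetic anhydride, CC(=O)OC(C)=O
Why: Kinetically selective acetylation of the primary allylic C13 hydroxyl over the hindered secondary C8 hydroxyl, the primary acetate also being the thermodynamically preferred position.

Step 14
Reactants: 23 (1(10)Z,4S,5R,6R,8R)-13-acetoxy-4,5-epoxy-8-hydroxygermacra-1(10),7(11)-dien-12,6-olide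
Product: 24 (1R,4S,5R,6R,8R,10S)-13-acetoxy-1,10:4,5-diepoxy-8-hydroxygermacr-7(11)-en-12,6-olide
Conditions: VO(acac)2 (10 mol %), t-BuOOH (anhydrous), 2,6-lutidine (20 mol %), CH2Cl2, 0 °C to rt
Reagents that add atoms: tert-butyl hydroperoxide, CC(C)(C)OO
Why: Hydroxyl-directed vanadium-catalysed epoxidation, in which the C8 vanadate ester delivers the peroxide oxygen to the face of the homoallylic Z olefin on which O8 lies, should set C10 (S) and C1 (R) syn to the C8–O bond; the electron-poor butenolide olefin is inert and lutidine buffers the medium.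

Step 15
Reactants: 24 (1R,4S,5R,6R,8R,10S)-13-acetoxy-1,10:4,5-diepoxy-8-hydroxygermacr-7(11)-en-12,6-olide
Product: 25 (1R,4S,5R,6R,8R,10S)-13-acetoxy-1,10:4,5-diepoxy-8-(2-methylprop-2-enoyloxy)germacr-7(11)-en-12,6-olide (CNP0212980.1)
Conditions: methacrylic anhydride, Et3N, DMAP (cat.), CH2Cl2, 0 °C to rt
Reagents that add atoms: methacrylic anhydride, C=C(C)C(=O)OC(=O)C(C)=C
Why: DMAP-catalysed acylation of the C8 hydroxyl under a base too weak to deprotonate the butenolide γ-position completes the target.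

**Compound list**

1 | nerol, (2Z)-3,7-dimethylocta-2,6-dien-1-ol | CC(C)=CCC/C(C)=C\CO | starting material
2 | [(2R,3S)-3-methyl-3-(4-methylpent-3-en-1-yl)oxiran-2-yl]methanol | CC(C)=CCC[C@]1(C)O[C@@H]1CO | intermediate
3 | ozonide (1,2,4-trioxolane) of 2 | CC1(C)OOC(CC[C@]2(C)O[C@@H]2CO)O1 | intermediate (not isolated)
4 | 3-[(2S,3R)-3-(hydroxymethyl)-2-methyloxiran-2-yl]propanal | O=CCC[C@]1(C)O[C@@H]1CO | intermediate
5 | [(2R,3S)-3-(but-3-en-1-yl)-3-methyloxiran-2-yl]methanol | C=CCC[C@]1(C)O[C@@H]1CO | intermediate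
6 | (2S,3S)-3-(but-3-en-1-yl)-3-methyloxirane-2-carbaldehyde | C=CCC[C@]1(C)O[C@@H]1C=O | intermediate
7 | 2-methylpropene | CC(C)=C | starting material
8 | methyl glyoxylate | COC(=O)C=O | starting material
9 | methyl (2R)-2-hydroxy-4-methylpent-4-enoate | COC(=O)[C@H](O)CC(C)=C | intermediate
10 | methyl (2R)-2-(tert-butyldimethylsilyloxy)-4-methylpent-4-enoate | COC(=O)[C@H](O[Si](C)(C)C(C)(C)C)CC(C)=C | intermediate
11 | (2R)-2-(tert-butyldimethylsilyloxy)-N-methoxy-N,4-dimethylpent-4-enamide | CON(C)C(=O)[C@H](O[Si](C)(C)C(C)(C)C)CC(C)=C | intermediate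
12 | methyl 3-(tert-butyldimethylsilyloxy)propanoate | COC(=O)CCO[Si](C)(C)C(C)(C)C | starting material
13 | lithium enolate of 12 | [Li]OC(OC)=CCO[Si](C)(C)C(C)(C)C | intermediate (not isolated)
14 | chelated tetrahedral adduct of 13 and 11 | COC(=O)C(CO[Si](C)(C)C(C)(C)C)C(O[Li])(N(C)OC)[C@H](O[Si](C)(C)C(C)(C)C)CC(C)=C | intermediate (not isolated)
15 | methyl (4R)-4-(tert-butyldimethylsilyloxy)-2-[(tert-butyldimethylsilyloxy)methyl]-6-methyl-3-oxohept-6-enoate | COC(=O)C(CO[Si](C)(C)C(C)(C)C)C(=O)[C@H](O[Si](C)(C)C(C)(C)C)CC(C)=C | intermediate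
16 | sodium (Z)-enolate of 15 | COC(=O)/C(CO[Si](C)(C)C(C)(C)C)=C(\O[Na])[C@H](O[Si](C)(C)C(C)(C)C)CC(C)=C | intermediate (not isolated)
17 | methyl (2Z,4R)-4-(tert-butyldimethylsilyloxy)-2-[(tert-butyldimethylsilyloxy)methyl]-6-methyl-3-(trifluoromethylsulfonyloxy)hepta-2,6-dienoate | COC(=O)/C(CO[Si](C)(C)C(C)(C)C)=C(\OS(=O)(=O)C(F)(F)F)[C@H](O[Si](C)(C)C(C)(C)C)CC(C)=C | intermediate
18 | alkenylchromium dichloride from 17 (trivalent chromium on C7, cis to the ester) | COC(=O)/C(CO[Si](C)(C)C(C)(C)C)=C(\[Cr](Cl)Cl)[C@H](O[Si](C)(C)C(C)(C)C)CC(C)=C | intermediate (not isolated)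
19 | open-chain hydroxy ester (C6 carbinol cis to the methyl ester) | C=CCC[C@]1(C)O[C@@H]1[C@H](O)/C(=C(/CO[Si](C)(C)C(C)(C)C)C(=O)OC)[C@H](O[Si](C)(C)C(C)(C)C)CC(C)=C | intermediate (not isolated)
20 | (5R)-5-[(2R,3S)-3-(but-3-en-1-yl)-3-methyloxiran-2-yl]-4-[(1R)-1-(tert-butyldimethylsilyloxy)-3-methylbut-3-en-1-yl]-3-[(tert-butyldimethylsilyloxy)methyl]furan-2(5H)-one | C=CCC[C@]1(C)O[C@@H]1[C@@H]1OC(=O)C(CO[Si](C)(C)C(C)(C)C)=C1[C@H](O[Si](C)(C)C(C)(C)C)CC(C)=C | intermediate
21 | (1(10)Z,4S,5R,6R,8R)-8,13-bis(tert-butyldimethylsilyloxy)-4,5-epoxygermacra-1(10),7(11)-dien-12,6-olide | CC(C)(C)[Si](C)(C)O[C@@H]1C/C(C)=C\CC[C@]2(C)O[C@@H]2[C@@H]2OC(=O)C(CO[Si](C)(C)C(C)(C)C)=C21 | intermediate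
22 | (1(10)Z,4S,5R,6R,8R)-4,5-epoxy-8,13-dihydroxygermacra-1(10),7(11)-dien-12,6-olide | O[C@@H]1C/C(C)=C\CC[C@]2(C)O[C@@H]2[C@@H]2OC(=O)C(CO)=C21 | intermediate
23 | (1(10)Z,4S,5R,6R,8R)-13-acetoxy-4,5-epoxy-8-hydroxygermacra-1(10),7(11)-dien-12,6-olide | O[C@@H]1C/C(C)=C\CC[C@]2(C)O[C@@H]2[C@@H]2OC(=O)C(COC(C)=O)=C21 | intermediate
24 | (1R,4S,5R,6R,8R,10S)-13-acetoxy-1,10:4,5-diepoxy-8-hydroxygermacr-7(11)-en-12,6-olide | O[C@@H]1C[C@]2(C)O[C@@H]2CC[C@]2(C)O[C@@H]2[C@@H]2OC(=O)C(COC(C)=O)=C21 | intermediate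
25 | (1R,4S,5R,6R,8R,10S)-13-acetoxy-1,10:4,5-diepoxy-8-(2-methylprop-2-enoyloxy)germacr-7(11)-en-12,6-olide | C=C(C)C(=O)O[C@@H]1C[C@]2(C)O[C@@H]2CC[C@]2(C)O[C@@H]2[C@@H]2OC(=O)C(COC(C)=O)=C21 | target

**Step count and risks**

Total steps: 15. Longest linear sequence: 11 steps (steps 5 to 15).

Steps most likely to fail:

1. Step 11 (ring-closing metathesis). Intermolecular metathesis at the C1 vinyl group may outrun closure of the strained ring; the 1,1-disubstituted C10 olefin may engage too slowly, so that the catalyst decays first; the geometry may erode. The fallback forms the same C1–C10 bond reductively; it sets out from 20 and comes back at 21. Both terminal olefins of 20 are cleaved (O3, CH2Cl2, −78 °C; then PPh3) to the keto aldehyde F1, which carries the C1 aldehyde and the C10 methyl ketone. Pinacol cyclisation with SmI2 (THF, high dilution, −78 °C to rt) should give the cis-1,10-diol F2 through a chelated ketyl. Thiocarbonyldiimidazole (DMAP, toluene, 80 °C) converts it into the cyclic thionocarbonate F3. Stereospecific syn elimination with 1,3-dimethyl-2-phenyl-1,3,2-diazaphospholidine (40 °C, Corey–Winter olefination in its mild variant) then gives the Z olefin 21.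

2. Step 14 (directed epoxidation). The vanadium-bound C8 alkoxide may open the 4,5-oxirane transannularly instead of delivering oxygen, or delivery may occur with poor facial selectivity if the ring conformer that places O8 over the olefin is not populated. The fallback replaces hydroxyl delivery by steric control; it sets out from 23 and comes back at 25. Alcohol 23 is first esterified (methacrylic anhydride, Et3N, DMAP) to the 8-O-methacryloyl olefin F4. Dimethyldioxirane (acetone, 0 °C) then epoxidises only the electron-rich C1=C10 olefin, expected from the exposed face of the conformer in which the 8-acyloxy group is pseudo-equatorial, to give 25 directly.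

3. Step 10 (Nozaki–Hiyama–Kishi union). The tetrasubstituted alkenylchromium may add too slowly and be protonated, the Felkin–Anh preference at C6 may be low, or chloride may open the epoxy aldehyde. The fallback sets C6 by reduction instead of addition; it sets out from 17 and 6 and comes back at 20. Triflate 17 is converted (Me3SnSnMe3, Pd(PPh3)4, LiCl, THF, 60 °C) into the alkenylstannane F5. Aldehyde 6 is oxidised (NaClO2, NaH2PO4, 2-methylbut-2-ene) to the glycidic acid F6 and condensed with thiophenol (DCC, DMAP) to the S-phenyl thioester F7. Liebeskind–Srogl coupling of F5 with F7 (Pd2(dba)3, tri(2-furyl)phosphine, monovalent copper diphenylphosphinate CuO2PPh2, THF) gives the γ-keto enoate F8. Chelation-controlled reduction with Zn(BH4)2 (Et2O, −20 °C), which is anti-selective for α,β-epoxy ketones, should give hydroxy ester 19, which lactonises to 20.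

**Further compounds**

F1 | step 11 | keto aldehyde from double ozonolysis of 20 (C1 aldehyde, C10 methyl ketone) | O=CCC[C@]1(C)O[C@@H]1[C@@H]1OC(=O)C(CO[Si](C)(C)C(C)(C)C)=C1[C@H](O[Si](C)(C)C(C)(C)C)CC(C)=O
F2 | step 11 | cis-1,10-diol of the ten-membered ring (pinacol product) | CC(C)(C)[Si](C)(C)O[C@@H]1CC(C)(O)C(O)CC[C@]2(C)O[C@@H]2[C@@H]2OC(=O)C(CO[Si](C)(C)C(C)(C)C)=C21
F3 | step 11 | cyclic 1,10-thionocarbonate of F2 | CC(C)(C)[Si](C)(C)O[C@@H]1CC2(C)OC(=S)OC2CC[C@]2(C)O[C@@H]2[C@@H]2OC(=O)C(CO[Si](C)(C)C(C)(C)C)=C21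
F4 | step 14 | (1(10)Z,4S,5R,6R,8R)-13-acetoxy-4,5-epoxy-8-(2-methylprop-2-enoyloxy)germacra-1(10),7(11)-dien-12,6-olide | C=C(C)C(=O)O[C@@H]1C/C(C)=C\CC[C@]2(C)O[C@@H]2[C@@H]2OC(=O)C(COC(C)=O)=C21
F5 | step 10 | methyl (2Z,4R)-4-(tert-butyldimethylsilyloxy)-2-[(tert-butyldimethylsilyloxy)methyl]-6-methyl-3-(trimethylstannyl)hepta-2,6-dienoate | COC(=O)/C(CO[Si](C)(C)C(C)(C)C)=C(\[Sn](C)(C)C)[C@H](O[Si](C)(C)C(C)(C)C)CC(C)=C
F6 | step 10 | 3-(but-3-en-1-yl)-3-methyloxirane-2-carboxylic acid (configuration of 6 retained) | C=CCC[C@]1(C)O[C@@H]1C(=O)O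
F7 | step 10 | S-phenyl 3-(but-3-en-1-yl)-3-methyloxirane-2-carbothioate (configuration of 6 retained) | C=CCC[C@]1(C)O[C@@H]1C(=O)Sc1ccccc1
F8 | step 10 | γ-keto enoate (C6 ketone cis to the methyl ester) | C=CCC[C@]1(C)O[C@@H]1C(=O)/C(=C(/CO[Si](C)(C)C(C)(C)C)C(=O)OC)[C@H](O[Si](C)(C)C(C)(C)C)CC(C)=C
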